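**Assumptions (one line each)**
- Numbering follows the bicyclo[3.2.1]octene skeleton of the target: C1 = bridgehead between the two carbonyls, C2 = enone C=O, C3 = enone CH, C4 = styryl-bearing carbon, C5 = other bridgehead, C6 = CH(3,5-dihydroxyphenyl), C7 = CH(4-hydroxyphenyl), C8 = bridging C=O.
- The target is (1R,5S,6R,7R), with the C7 aryl syn to the C8 bridge and the C6 aryl syn to the enone bridge; the two aryls are trans.
- The lipase is taken to give the (1S,4R)-monoacetate from the meso-diacetate, as recalled from the literature; if a given lipase batch gives the antipode, lipase acetylation of the meso-diol (vinyl acetate) supplies the enantiomer drawn.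
- The C2 carbinol (compounds 16–20) is carried as an epimer mixture and converges at step 16.
- TIPS = Si(i-Pr)3, TES = SiEt3, TBS = Si(t-Bu)Me2, TMS = SiMe3.

**Retrosynthetic overview**
1. Target 22 ⇐ tetra-TIPS dione 21 ⇐ bicyclic C2 carbinol 19/20 (deprotect and oxidise last, so C1 is never an epimerisable β-diketone carbon before the bicycle exists).
2. Six-membered enone ring, closed last: C4–C5 bond by Au(I) 6-endo-dig cyclisation of silyl enol ether 18 onto an enyne tethered at C1. The tether forces the new bridge cis to the C6 aryl.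
3. C1–C2 bond and C7 aryl: Cu-catalysed trans conjugate addition of the 4-silyloxyphenyl Grignard to (S)-enone 6, then aldol of that enolate with enynal 15.
4. Enone 6 ⇐ Ni-catalysed allylic arylation (inversion) of monoacetate 2 ⇐ lipase desymmetrisation of meso-diacetate 1, which fixes the absolute configuration.
5. Ring order: the cyclopentane (C1, C5–C8) is present from 1; the cyclohexenone ring is formed in step 14.

---

**Step 1**
Reactants: 1, cis-3,5-diacetoxycyclopent-1-ene (meso)
Product: 2, (1S,4R)-cis-4-acetoxycyclopent-2-en-1-ol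
Conditions: immobilised Candida antarctica lipase B (Novozym 435), MeOH (2–3 equiv), MTBE, rt; filter off enzyme
Reagents that add atoms: none
Why: Lipase-catalysed enantiotopic-group-selective deacetylation (enzymatic desymmetrisation of a meso-diester) cleaves only the acetate on the (S)-carbon, converting the achiral diacetate into one enantiomer of the monoacetate.

**Step 2**
Reactants: 3, 5-bromoresorcinol
Product: 4, 1-bromo-3,5-bis(triisopropylsilyloxy)benzene
Conditions: TIPSCl (2.3 equiv), imidazole, DMF, rt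
Reagents that add atoms: TIPSCl, CC(C)[Si](Cl)(C(C)C)C(C)C
Why: Standard phenol silylation; aryl TIPS ethers tolerate the organometallic, enolate and gold steps and come off with fluoride at the end.

**Step 3**
Reactants: 2; 4
Product: 5, (1S,4S)-trans-4-[3,5-bis(triisopropylsilyloxy)phenyl]cyclopent-2-en-1-ol
Conditions: 4, n-BuLi, THF, −78 °C; B(OMe)3, −78→0 °C; then 2, NiCl2(PPh3)2 (10 mol %), NaI, t-BuCN, THF, rt→45 °C; chromatograph away any cis or 1,2-isomer
Reagents that add atoms: none (the aryl group comes from 4)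
Why: Ni-catalysed allylic arylation with a lithium arylborate (Tsuji–Trost type with a hard nucleophile): ionisation anti to OAc, then aryl delivery from the metal face, gives net inversion and the trans-1,4 product, so the aryl carbon is (S); any cis isomer must be removed because it would become the enantiomeric enone in step 4.

**Step 4**
Reactants: 5
Product: 6, (S)-4-[3,5-bis(triisopropylsilyloxy)phenyl]cyclopent-2-en-1-one
Conditions: activated MnO2, CH2Cl2, rt
Reagents that add atoms: none
Why: Neutral allylic alcohol oxidation; avoiding base keeps the acidic benzylic γ-hydrogen, and therefore the stereocentre, intact.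

**Step 5**
Reactants: 7, 4-bromophenol
Product: 8, (4-bromophenoxy)triisopropylsilane
Conditions: TIPSCl, imidazole, DMF, rt
Reagents that add atoms: TIPSCl, CC(C)[Si](Cl)(C(C)C)C(C)C
Why: Phenol silylation to allow Grignard formation.

**Step 6**
Reactants: 6; 8
Product: 9, (3R,4S)-trans-4-[3,5-bis(triisopropylsilyloxy)phenyl]-3-[4-(triisopropylsilyloxy)phenyl]-1-(trimethylsilyloxy)cyclopent-1-ene
Conditions: 8, Mg, THF; then CuBr·SMe2 (10 mol %), TMSCl (2 equiv), THF, −78 °C, add 6; Et3N quench, non-aqueous work-up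
Reagents that add atoms: TMSCl, C[Si](C)(C)Cl
Why: TMSCl-accelerated Cu-catalysed conjugate addition; the aryl adds anti to the existing C4 aryl (substrate control) to give the trans-diaryl unit, and the enolate is trapped regiospecifically on the side that becomes C1.

**Step 7**
Reactants: 10, 4-hydroxybenzaldehyde
Product: 11, 4-(triisopropylsilyloxy)benzaldehyde
Conditions: TIPSCl, imidazole, DMF, rt
Reagents that add atoms: TIPSCl, CC(C)[Si](Cl)(C(C)C)C(C)C
Why: Phenol silylation.

**Step 8**
Reactants: 11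
Product: 12, (E)-1-(2-iodoethenyl)-4-(triisopropylsilyloxy)benzene
Conditions: CrCl2 (6 equiv), CHI3 (2 equiv), THF/dioxane, 0 °C→rt
Reagents that add atoms: iodoform, IC(I)I
Why: Takai olefination gives the (E)-vinyl iodide from an aromatic aldehyde with high selectivity, fixing the styryl geometry.

**Step 9**
Reactants: 12; 13, propargyl alcohol
Product: 14, (E)-5-[4-(triisopropylsilyloxy)phenyl]pent-4-en-2-yn-1-ol
Conditions: PdCl2(PPh3)2 (2 mol %), CuI (4 mol %), Et3N, THF, rt
Reagents that add atoms: none (both partners are numbered reactants)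
Why: Sonogashira coupling proceeds with retention of the (E)-alkene geometry.

**Step 10**
Reactants: 14
Product: 15, (E)-5-[4-(triisopropylsilyloxy)phenyl]pent-4-en-2-ynal
Conditions: activated MnO2, CH2Cl2, rt; use immediately
Reagents that add atoms: none
Why: Selective oxidation of a propargylic alcohol to the ynal.

**Step 11**
Reactants: 9; 15
Product: 16, (2R,3R,4S)-4-[3,5-bis(triisopropylsilyloxy)phenyl]-2-{(E)-1-hydroxy-5-[4-(triisopropylsilyloxy)phenyl]pent-4-en-2-yn-1-yl}-3-[4-(triisopropylsilyloxy)phenyl]cyclopentan-1-one (carbinol epimers)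
Conditions: MeLi (1.0 equiv), THF, 0 °C, 20 min; −78 °C, then 15; AcOH/THF quench at −78 °C
Reagents that add atoms: none
Why: Regiospecific lithium enolate from the silyl enol ether undergoes aldol 1,2-addition to the ynal (as in prostaglandin three-component couplings); the aldehyde approaches anti to the adjacent aryl, giving the 2,3-trans (all-trans) ring.

**Step 12**
Reactants: 16
Product: 17, the triethylsilyl ether of 16 (2R,3R,4S; carbinol epimers)
Conditions: TESOTf, 2,6-lutidine, CH2Cl2, −78 °C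
Reagents that add atoms: TESOTf, CC[Si](CC)(CC)OS(=O)(=O)C(F)(F)F
Why: Low-temperature silylation protects the β-hydroxy ketone without retro-aldol or epimerisation; alkyl TES is removable later in the presence of aryl TIPS.

**Step 13**
Reactants: 17
Product: 18, (3R,4R,5R)-1-(tert-butyldimethylsilyloxy)-3-[3,5-bis(triisopropylsilyloxy)phenyl]-4-[4-(triisopropylsilyloxy)phenyl]-5-{(E)-1-(triethylsilyloxy)-5-[4-(triisopropylsilyloxy)phenyl]pent-4-en-2-yn-1-yl}cyclopent-1-ene
Conditions: LDA (1.2 equiv), THF, −78 °C; TBSCl, DMPU, −78→0 °C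
Reagents that add atoms: TBSCl, CC(C)(C)[Si](C)(C)Cl
Why: Kinetic deprotonation takes the unhindered CH2 rather than the tertiary α-CH, so the enol ether forms on the side needed for ring closure and β-elimination of the OTES group is avoided.

**Step 14**
Reactants: 18
Product: 19, (1R,5S,6R,7R)-6-[3,5-bis(triisopropylsilyloxy)phenyl]-2-(triethylsilyloxy)-7-[4-(triisopropylsilyloxy)phenyl]-4-{(E)-2-[4-(triisopropylsilyloxy)phenyl]ethenyl}bicyclo[3.2.1]oct-3-en-8-one (C2 epimers)
Conditions: [JohnPhosAu(MeCN)]SbF6 (5 mol %), i-PrOH (2 equiv), CH2Cl2, 0 °C→rt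
Reagents that add atoms: none
Why: Au(I)-catalysed Conia-ene-type 6-endo-dig carbocyclisation of the silyl enol ether onto the alkyne forms C4–C5; the styryl group biases attack to the distal alkyne carbon, and the tether, fixed trans to the C7 aryl, can only reach the face cis to the C6 aryl, which sets the C5 bridgehead.

**Step 15**
Reactants: 19
Product: 20, the corresponding C2 alcohol (2-hydroxy; C2 epimers)
Conditions: HF·pyridine, excess pyridine, THF, 0 °C
Reagents that add atoms: none
Why: Buffered HF cleaves the secondary alkyl TES ether in preference to the aryl TIPS ethers and avoids acid-promoted ionisation of the dienylic carbinol.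

**Step 16**
Reactants: 20
Product: 21, (1R,5S,6R,7R)-6-[3,5-bis(triisopropylsilyloxy)phenyl]-7-[4-(triisopropylsilyloxy)phenyl]-4-{(E)-2-[4-(triisopropylsilyloxy)phenyl]ethenyl}bicyclo[3.2.1]oct-3-ene-2,8-dione
Conditions: Dess–Martin periodinane, NaHCO3, CH2Cl2, 0 °C→rt
Reagents that add atoms: none
Why: Dess–Martin oxidation of the allylic alcohol gives the enone and merges both C2 epimers; C1 is now a bridgehead and cannot epimerise.

**Step 17**
Reactants: 21
Product: 22, (1R,5S,6R,7R)-6-(3,5-dihydroxyphenyl)-7-(4-hydroxyphenyl)-4-[(E)-2-(4-hydroxyphenyl)ethenyl]bicyclo[3.2.1]oct-3-ene-2,8-dione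
Conditions: TBAF/AcOH (1:1, 5 equiv), THF, 0 °C→rt; pH 6 buffer work-up
Reagents that add atoms: none
Why: Buffered fluoride removes all four aryl silyl ethers without exposing the non-enolisable bridged β-diketone to nucleophilic base (retro-Claisen).

---

**Compound list**

1 | cis-3,5-diacetoxycyclopent-1-ene (meso) | CC(=O)O[C@@H]1C[C@H](OC(C)=O)C=C1 | starting material
2 | (1S,4R)-cis-4-acetoxycyclopent-2-en-1-ol | CC(=O)O[C@@H]1C[C@H](O)C=C1 | intermediate
3 | 5-bromoresorcinol | Oc1cc(O)cc(Br)c1 | starting material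
4 | 1-bromo-3,5-bis(triisopropylsilyloxy)benzene | Brc1cc(O[Si](C(C)C)(C(C)C)C(C)C)cc(O[Si](C(C)C)(C(C)C)C(C)C)c1 | intermediate
5 | (1S,4S)-trans-4-[3,5-bis(TIPSO)phenyl]cyclopent-2-en-1-ol | O[C@@H]1C=C[C@@H](c2cc(O[Si](C(C)C)(C(C)C)C(C)C)cc(O[Si](C(C)C)(C(C)C)C(C)C)c2)C1 | intermediate
6 | (S)-4-[3,5-bis(TIPSO)phenyl]cyclopent-2-en-1-one | O=C1C=C[C@@H](c2cc(O[Si](C(C)C)(C(C)C)C(C)C)cc(O[Si](C(C)C)(C(C)C)C(C)C)c2)C1 | intermediate
7 | 4-bromophenol | Oc1ccc(Br)cc1 | starting material
8 | (4-bromophenoxy)triisopropylsilane | Brc1ccc(O[Si](C(C)C)(C(C)C)C(C)C)cc1 | intermediate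
9 | (3R,4S)-TMS enol ether of the trans-3,4-diarylcyclopentanone | C[Si](C)(C)OC1=C[C@H](c2ccc(O[Si](C(C)C)(C(C)C)C(C)C)cc2)[C@@H](c2cc(O[Si](C(C)C)(C(C)C)C(C)C)cc(O[Si](C(C)C)(C(C)C)C(C)C)c2)C1 | intermediate
10 | 4-hydroxybenzaldehyde | O=Cc1ccc(O)cc1 | starting material
11 | 4-(triisopropylsilyloxy)benzaldehyde | O=Cc1ccc(O[Si](C(C)C)(C(C)C)C(C)C)cc1 | intermediate
12 | (E)-1-(2-iodoethenyl)-4-(triisopropylsilyloxy)benzene | I/C=C/c1ccc(O[Si](C(C)C)(C(C)C)C(C)C)cc1 | intermediate
13 | propargyl alcohol | C#CCO | starting material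
14 | (E)-5-[4-(TIPSO)phenyl]pent-4-en-2-yn-1-ol | OCC#C/C=C/c1ccc(O[Si](C(C)C)(C(C)C)C(C)C)cc1 | intermediate
15 | (E)-5-[4-(TIPSO)phenyl]pent-4-en-2-ynal | O=CC#C/C=C/c1ccc(O[Si](C(C)C)(C(C)C)C(C)C)cc1 | intermediate
16 | (2R,3R,4S)-aldol adduct (carbinol epimers) | O=C1C[C@H](c2cc(O[Si](C(C)C)(C(C)C)C(C)C)cc(O[Si](C(C)C)(C(C)C)C(C)C)c2)[C@@H](c2ccc(O[Si](C(C)C)(C(C)C)C(C)C)cc2)[C@@H]1C(O)C#C/C=C/c1ccc(O[Si](C(C)C)(C(C)C)C(C)C)cc1 | intermediate
17 | TES ether of 16 | O=C1C[C@H](c2cc(O[Si](C(C)C)(C(C)C)C(C)C)cc(O[Si](C(C)C)(C(C)C)C(C)C)c2)[C@@H](c2ccc(O[Si](C(C)C)(C(C)C)C(C)C)cc2)[C@@H]1C(O[Si](CC)(CC)CC)C#C/C=C/c1ccc(O[Si](C(C)C)(C(C)C)C(C)C)cc1 | intermediate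
18 | (3R,4R,5R)-TBS enol ether of 17 | CC(C)(C)[Si](C)(C)OC1=C[C@H](c2cc(O[Si](C(C)C)(C(C)C)C(C)C)cc(O[Si](C(C)C)(C(C)C)C(C)C)c2)[C@@H](c2ccc(O[Si](C(C)C)(C(C)C)C(C)C)cc2)[C@@H]1C(O[Si](CC)(CC)CC)C#C/C=C/c1ccc(O[Si](C(C)C)(C(C)C)C(C)C)cc1 | intermediate
19 | (1R,5S,6R,7R)-bicyclic 2-OTES enone precursor (C2 epimers) | CC[Si](CC)(CC)OC1C=C(/C=C/c2ccc(O[Si](C(C)C)(C(C)C)C(C)C)cc2)[C@H]2C(=O)[C@@H]1[C@H](c1ccc(O[Si](C(C)C)(C(C)C)C(C)C)cc1)[C@H]2c1cc(O[Si](C(C)C)(C(C)C)C(C)C)cc(O[Si](C(C)C)(C(C)C)C(C)C)c1 | intermediate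
20 | bicyclic C2 alcohol (C2 epimers) | OC1C=C(/C=C/c2ccc(O[Si](C(C)C)(C(C)C)C(C)C)cc2)[C@H]2C(=O)[C@@H]1[C@H](c1ccc(O[Si](C(C)C)(C(C)C)C(C)C)cc1)[C@H]2c1cc(O[Si](C(C)C)(C(C)C)C(C)C)cc(O[Si](C(C)C)(C(C)C)C(C)C)c1 | intermediate
21 | tetra-O-TIPS derivative of the target | O=C1C=C(/C=C/c2ccc(O[Si](C(C)C)(C(C)C)C(C)C)cc2)[C@H]2C(=O)[C@@H]1[C@H](c1ccc(O[Si](C(C)C)(C(C)C)C(C)C)cc1)[C@H]2c1cc(O[Si](C(C)C)(C(C)C)C(C)C)cc(O[Si](C(C)C)(C(C)C)C(C)C)c1 | intermediate
22 | (1R,5S,6R,7R)-6-(3,5-dihydroxyphenyl)-7-(4-hydroxyphenyl)-4-[(E)-2-(4-hydroxyphenyl)ethenyl]bicyclo[3.2.1]oct-3-ene-2,8-dione | O=C1C=C(/C=C/c2ccc(O)cc2)[C@H]2C(=O)[C@@H]1[C@H](c1ccc(O)cc1)[C@H]2c1cc(O)cc(O)c1 | target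

---

**Totals**
- Total steps: 17
- Longest linear sequence: 11 (steps 1, 3, 4, 6, 11–17)

**Three steps most likely to fail, with fallbacks**

1. **Step 14 (Au 6-endo-dig closure of the bridged ring).** Risks are 5-exo closure, protodesilylation of the enol ether, or side reactions of the electron-rich enyne.
 Fallback: trap the enolate from 9 with (Z)-3-iodoacrolein instead of 15 and close C4–C5 by Pd-catalysed intramolecular ketone α-alkenylation (Pd(PPh3)4, PhOK). After C2 oxidation to the unsubstituted enone, add the (E)-styryl group from 12 as a cuprate at C4 and regenerate the enone by Saegusa dehydrogenation; only C3 can enolise.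

2. **Step 3 (Ni allylic arylation).** Risks are 1,2- versus 1,4-regioselectivity and cis/trans leakage with the bulky arylborate, which would erode ee.
 Fallback: convert 2 into (S)-4-(tert-butyldimethylsilyloxy)cyclopent-2-enone (TBS protection, acetate removal, oxidation). Add the aryl cuprate from 4 anti to the OTBS group and eliminate silanolate (DBU) to reach 6 by conjugate addition–elimination.

3. **Step 13 (kinetic enol silylation of a β-silyloxy ketone).** Risks are E1cB loss of the OTES group or enolisation on the wrong side.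
 Fallback: remove the β-oxygen during ring construction. C-alkylate the enolate from 9 with the propargylic bromide made from 14, so C2 is CH2 through enol silylation and Au cyclisation, then install the C2 carbonyl last by allylic oxidation (SeO2/TBHP or CrO3·3,5-dimethylpyrazole); the only other allylic position is a bridgehead.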